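Per hour at 110 °C, links Z, formed from end groups E and L, pass on to the other product X at a pace that the earlier runs can give.

| flask | E | L | temperature | remark | time |
|---|---|---|---|---|---|
| Sunday's | 14 mM | 13.3 mM | 95 °C | run made earlier |  |
| Wednesday's | 14 mM | 19 mM | 110 °C | run made earlier |  |
| Saturday's | 14 mM | 29 mM | 95 °C | run made earlier |  |
| Monday's | 28 mM | 13.3 mM | 110 °C | run made earlier |  |
| eta | 14 mM | 13.3 mM (fed, over 8.0 min) | 110 °C | all else is in the flask from the start; the feed brings no volume worth counting | 3.0 h |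
| zeta | 14 mM | 13.3 mM (fed, over 80 min) | 110 °C | all else is in the flask from the start; the feed brings no volume worth counting | 3.0 h |
| alpha | 14 mM (fed, over 80 min) | 13.3 mM | 110 °C | all else is in the flask from the start; the feed brings no volume worth counting | 3.0 h |
| theta | 14 mM | 13.3 mM (fed, over 80 min) |  | the addition at 90 °C, then warmed to 110 °C; the feed brings no volume worth counting | 3.0 h |

- Sunday's (time / h: Z / %, X / %): 0.250: 52.9, 0; 0.417: 55.0, 0.7; 0.667: 56.3, 0.8; 1.00: 56.3, 2.1; 2.00: 54.8, 4.5; 3.00: 53.2, 6.4; 4.00: 50.9, 9.1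
- Wednesday's (time / h: Z / %, X / %): 0.250: 56.1, 2.2; 0.333: 56.0, 3.0; 0.500: 54.0, 4.8; 0.833: 50.5, 8.2; 1.33: 46.6, 13.4; 2.00: 42.6, 19.5; 3.00: 36.9, 24.6
- Saturday's (time / h: Z / %, X / %): 0.500: 65.6, 2.4; 0.667: 64.7, 2.2; 1.00: 64.0, 4.3; 2.00: 60.9, 7.1; 3.00: 59.0, 11.1; 4.00: 56.2, 14.2; 6.00: 51.5, 19.9
- Monday's (time / h: Z / %, X / %): 0.250: 40.9, 0.9; 0.833: 38.8, 1.6; 1.33: 38.6, 3.3; 2.00: 36.6, 4.6; 3.00: 34.5, 7.0

(readings scatter by 0.5 percentage points)

- what was read earlier has a scatter of 0.5 percentage points, one standard deviation
- a reading or a percentage of Z counts all its forms, free or not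

1. the flask with the highest share of Z in Z plus X ("all alike" if they lie within 1.5 percentage points) (eta / zeta / alpha / theta / all alike)
2. share of Z in Z plus X at the end, eta
3. share of Z in Z plus X at the end, zeta
4. share of Z in Z plus X at the end, alpha
5. share of Z in Z plus X at the end, theta

Does X come out of Z? In Wednesday's run X gains 22 percentage points while Z + X gains 3.2 points, which is less, so the share S = Z/(Z + X) shows how long Z has aged.

How fast does it age at these charges? Take the ageing constant w = ln(1/S)/t, a pseudo-first-order constant. The last readings give 0.170 h⁻¹ for Wednesday's run and 0.0616 h⁻¹ for Monday's, which is slower and has more E against L. Eta's ratio of E to L lies between them, and interpolating in the logarithm of that ratio gives w = 0.133 h⁻¹.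

What does a feed change? Eta's feed of 8.0 min is short against 3.0 h, so its Z ages from the start, and this reckoning gives S = 67.0%. Zeta's steady feed takes half of 80 min off the mean age, giving 73.3%. Alpha has the same mean age, but L stands ahead of the incoming E, so Wednesday's constant gives 67.2%. Theta ages slowly during its feed, for which Sunday's 0.0379 h⁻¹ at 95 °C serves as a ceiling, so it reaches 78.1% and stands highest.

The forecast gives 67%, 73%, 63% and 75% for eta, zeta, alpha and theta and names theta, holding that “Theta forms almost no X during its” addition at 90 °C; it matches this reckoning on eta and zeta and lies lower on alpha and theta.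

The simulation gives 65.2%, 70.9%, 68.9% and 76.4%, with theta highest.

    Z → X (k = 0.00800 min⁻¹, Ea = 114 kJ mol⁻¹)
    E + L ⇌ Z + Q (K = 1.90, k = 42.0 M⁻¹ min⁻¹, Ea = 77.0 kJ mol⁻¹, ΔH = −83.0 kJ mol⁻¹)
    E + Z ⇌ D, settled at all times (K = 1000 M⁻¹, ΔH = −45.0 kJ mol⁻¹)
    L → J (k = 0.00510 min⁻¹, Ea = 126 kJ mol⁻¹)
    (constants at 110 °C)

In eta at the end, E + L ⇌ Z + Q relaxes with a half-life of 1.72 min, much shorter than the 1.4 h half-life of free Z, the Z not held in D, on its way to X. Eta's share reads back as w = 0.143 h⁻¹, against 0.133 h⁻¹ reckoned from the runs. A neighbour of eta charged with 5.3 mM of L ends at a share of 80.9%, which reads back as 0.0707 h⁻¹, about half of that reckoned w.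

(The data stem from a simulated flask with made-up constants, and the scatter is random.)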